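**Retrosynthesis (germacrane numbering C1–C15 is used for every intermediate)**
1. Target ⇒ E,E-germacra-1(10),4-dienolide by double outer-face epoxidation; C8 ester ⇒ 8α-alcohol + chlorohydrin acid; 8α-alcohol ⇒ 8-ketone (CBS reduction).
2. Key disconnection C7–C8: the 10-membered carbocycle ⇒ a 13-membered macrolactone (C8 carboxyl esterified by the C13 hydroxyl of a 4-iodobutenolide). An alkenylmagnesium at C7 attacks the lactone carbonyl, contracts the ring 13 → 10 and releases the C13 alkoxide, which is acetylated.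
3. Macrolactone ⇒ hydroxy acid (Mitsunobu); iodobutenolide ⇒ 2,3-allenoate (iodolactonisation) ⇒ propargylic carbonate (Pd/CO) ⇒ enal + silyl propargyl ether (asymmetric alkynylation sets C6).
4. Enal ⇒ two Zr-catalysed carboaluminations of terminal alkynes (both E-trisubstituted olefins) joined by a Negishi coupling; the remaining carbons come from Me3Al, CH2O and CO.
5. Ring order: butenolide → 13-membered macrolactone → 10-membered carbocycle → two epoxides.

Assumption: enantiopure (R)-3-chloro-2-hydroxy-2-methylpropanoic acid and the three silyl-capped C4/C3 alkynes are purchased.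

**Step 1**
Reactants: 1 tert-butyl(but-3-yn-1-yloxy)dimethylsilane
Product: 3 (E)-tert-butyl[(4-iodo-3-methylbut-3-en-1-yl)oxy]dimethylsilane, via alkenylalane 2 (not isolated)
Conditions: Me3Al (2 equiv), Cp2ZrCl2 (0.2 equiv), CH2Cl2, 0 °C → rt; then I2, THF, −30 → 0 °C
Reagents that add atoms: trimethylaluminium C[Al](C)C; iodine II
Why: Negishi Zr-catalysed carboalumination adds Me and Al syn across the terminal alkyne (Al on the terminal carbon) and iodinolysis of the C–Al bond with retention gives the E-iodide; silyl ethers are tolerated.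

**Step 2**
Reactants: 3 (E)-tert-butyl[(4-iodo-3-methylbut-3-en-1-yl)oxy]dimethylsilane; 4 (4-bromobut-1-yn-1-yl)trimethylsilane
Product: 6 (E)-tert-butyldimethyl{[3-methyl-8-(trimethylsilyl)oct-3-en-7-yn-1-yl]oxy}silane, via organozinc bromide 5 (not isolated)
Conditions: 4, Zn dust, LiCl, THF, 50 °C; then 3, Pd(PPh3)4 (3 mol %), THF, 25 °C
Reagents that add atoms: none
Why: Negishi sp2–sp3 cross-coupling of an alkylzinc halide with an alkenyl iodide proceeds with retention of the E geometry and tolerates the silyl ether and the silyl-capped alkyne.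

**Step 3**
Reactants: 6 (E)-tert-butyldimethyl{[3-methyl-8-(trimethylsilyl)oct-3-en-7-yn-1-yl]oxy}silane
Product: 7 (E)-tert-butyldimethyl[(3-methyloct-3-en-7-yn-1-yl)oxy]silane
Conditions: K2CO3 (0.2 equiv), MeOH, 25 °C
Reagents that add atoms: none
Why: Methanolysis of the alkynyl C–Si bond (alkyne protodesilylation) is selective over the alkyl TBS ether.

**Step 4**
Reactants: 7 (E)-tert-butyldimethyl[(3-methyloct-3-en-7-yn-1-yl)oxy]silane
Product: 10 (2E,6E)-9-(tert-butyldimethylsilyloxy)-3,7-dimethylnona-2,6-dien-1-ol, via alkenylalane 8 (not isolated), via lithium alanate 9 (not isolated)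
Conditions: Me3Al (2 equiv), Cp2ZrCl2 (0.2 equiv), CH2Cl2, rt; evaporate; n-BuLi, hexane–THF, −78 °C; (CH2O)n, → rt; aq. NH4Cl
Reagents that add atoms: trimethylaluminium C[Al](C)C; formaldehyde C=O
Why: A second Negishi carboalumination (syn, so the new olefin is E) followed by ate-complex formation and hydroxymethylation with formaldehyde is the standard entry to E-3-methylalk-2-en-1-ols; the existing trisubstituted olefin is inert.

**Step 5**
Reactants: 10 (2E,6E)-9-(tert-butyldimethylsilyloxy)-3,7-dimethylnona-2,6-dien-1-ol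
Product: 11 (2E,6E)-9-(tert-butyldimethylsilyloxy)-3,7-dimethylnona-2,6-dienal
Conditions: MnO2 (15 equiv), CH2Cl2, 25 °C
Reagents that add atoms: none
Why: MnO2 oxidation is selective for the allylic alcohol and gives the enal without E/Z isomerisation.

**Step 6**
Reactants: 11 (2E,6E)-9-(tert-butyldimethylsilyloxy)-3,7-dimethylnona-2,6-dienal; 12 tert-butyldiphenyl(prop-2-yn-1-yloxy)silane
Product: 15 (4S,5E,9E)-12-(tert-butyldimethylsilyloxy)-1-(tert-butyldiphenylsilyloxy)-6,10-dimethyldodeca-5,9-dien-2-yn-4-yl methyl carbonate, via alkynylzinc 13 (not isolated), via zinc alkoxide 14 (not isolated)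
Conditions: 12 (2.8 equiv), ZnMe2 (3 equiv), (R,R)-ProPhenol (20 mol %), Ph3PO (40 mol %), toluene, 0 °C; 11, 4 °C, 48 h; then ClCO2Me, pyridine, 0 °C
Reagents that add atoms: methyl chloroformate COC(=O)Cl
Why: Trost ProPhenol/zinc-catalysed asymmetric alkynylation of an enal sets C6 under ligand control (the (R,R)-ligand is chosen to give the 4S carbinol, the (S,S)-ligand gives its antipode) and the zinc alkoxide is acylated in the same flask to the carbonate needed for ionisation.

**Step 7**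
Reactants: 15 (4S,5E,9E)-12-(tert-butyldimethylsilyloxy)-1-(tert-butyldiphenylsilyloxy)-6,10-dimethyldodeca-5,9-dien-2-yn-4-yl methyl carbonate
Product: 16 methyl (Ra,5E,9E)-12-(tert-butyldimethylsilyloxy)-2-[(tert-butyldiphenylsilyloxy)methyl]-6,10-dimethyldodeca-2,3,5,9-tetraenoate
Conditions: Pd(OAc)2 (5 mol %), PPh3 (20 mol %), CO (10 atm), MeOH–THF, 25 °C
Reagents that add atoms: carbon monoxide [C-]#[O+]
Why: Tsuji carbonylation of a propargylic carbonate: zerovalent palladium displaces the carbonate anti (SN2′) to an allenylpalladium species that inserts CO with retention and is captured by the methoxide released from the carbonate, so the C6 centre is transferred to the allene axis (Ra); the hindered trisubstituted olefin ionises more slowly than the alkyne.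

**Step 8**
Reactants: 16 methyl (Ra,5E,9E)-12-(tert-butyldimethylsilyloxy)-2-[(tert-butyldiphenylsilyloxy)methyl]-6,10-dimethyldodeca-2,3,5,9-tetraenoate
Product: 17 (5R)-5-[(1E,5E)-8-(tert-butyldimethylsilyloxy)-2,6-dimethylocta-1,5-dien-1-yl]-3-[(tert-butyldiphenylsilyloxy)methyl]-4-iodofuran-2(5H)-one
Conditions: I2 (2 equiv), NaHCO3, MeCN–H2O (15:1), 25 °C; aq. Na2S2O3
Reagents that add atoms: iodine II; water O
Why: Ma-type iodolactonisation of a 2,3-allenoate: iodonium forms at the central allene carbon (C7) and the ester carbonyl oxygen attacks C6 anti, giving the β-iodobutenolide with axial-to-central chirality transfer (net inversion relative to 15, hence 5R), and water hydrolyses the dialkoxycarbenium ion.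

**Step 9**
Reactants: 17 (5R)-5-[(1E,5E)-8-(tert-butyldimethylsilyloxy)-2,6-dimethylocta-1,5-dien-1-yl]-3-[(tert-butyldiphenylsilyloxy)methyl]-4-iodofuran-2(5H)-one
Product: 18 (3E,7E)-8-{(2R)-4-[(tert-butyldiphenylsilyloxy)methyl]-3-iodo-5-oxo-2,5-dihydrofuran-2-yl}-3,7-dimethylocta-3,7-dienoic acid
Conditions: CrO3, H2SO4, H2O, acetone, 0 °C
Reagents that add atoms: water O
Why: Jones oxidation cleaves the primary TBS ether and oxidises the freed alcohol through the aldehyde hydrate to the β,γ-unsaturated acid, while the TBDPS ether, the vinyl iodide and the butenolide are stable to cold aqueous acid.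

**Step 10**
Reactants: 18 (3E,7E)-8-{(2R)-4-[(tert-butyldiphenylsilyloxy)methyl]-3-iodo-5-oxo-2,5-dihydrofuran-2-yl}-3,7-dimethylocta-3,7-dienoic acid
Product: 19 (3E,7E)-8-[(2R)-4-(hydroxymethyl)-3-iodo-5-oxo-2,5-dihydrofuran-2-yl]-3,7-dimethylocta-3,7-dienoic acid
Conditions: HF·pyridine, THF, 0 → 25 °C
Reagents that add atoms: none
Why: Fluoride desilylation under acidic, non-basic conditions removes the TBDPS ether without epimerising the base-sensitive C6–H.

**Step 11**
Reactants: 19 (3E,7E)-8-[(2R)-4-(hydroxymethyl)-3-iodo-5-oxo-2,5-dihydrofuran-2-yl]-3,7-dimethylocta-3,7-dienoic acid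
Product: 20 13-membered macrolactone of 19 (C8 carboxyl esterified by the C13 hydroxyl; ring C8(=O)–O–C13–C11=C7(I)–C6–C5=C4–C3–C2–C1=C10–C9; 6R, 1(10)E, 4E; the 12,6-butenolide bridges C11 and C6)
Conditions: PPh3 (5 equiv), DIAD (5 equiv), toluene–THF, slow addition, 0.002 M, −10 → 25 °C
Reagents that add atoms: none
Why: Mitsunobu macrolactonisation activates the primary allylic C13 alcohol for SN2 attack by the carboxylate, so the β,γ-unsaturated acid is never turned into an acyl electrophile that could isomerise; no stereocentre is touched and high dilution favours the 13-membered ring.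

**Step 12**
Reactants: 20 13-membered macrolactone of 19
Product: 23 (1(10)E,4E,6R)-13-acetoxy-8-oxogermacra-1(10),4,7(11)-trien-12,6-olide, via alkenylmagnesium 21 (not isolated), via magnesium alkoxide 22 (not isolated)
Conditions: i-PrMgCl·LiCl (1.1 equiv), THF (0.01 M), −78 °C, 30 min; then Ac2O (3 equiv), −78 → −20 °C; aq. NH4Cl
Reagents that add atoms: acetic anhydride CC(=O)OC(C)=O
Why: Proposed new method: iodine–magnesium exchange at the β-iodobutenolide (Knochel-type, faster than attack on either ester at −78 °C) puts a carbanion on C7 that is held cis and 1,4 to the lactone oxygen on C13, so it adds to the C8 carbonyl through a 5-exo-trig transition state and the tetrahedral intermediate collapses by expelling the C13 alkoxide, which turns the 13-membered lactone into the 10-membered carbocycle (new C7–C8 bond) in an exothermic step whose entropy cost was paid in step 11, and Ac2O traps the alkoxide as the C13 acetate before it can close back to a hemiketal; the closest known reactions are the Parham cyclisation, the anionic homo-Fries O→C acyl shift and SmI2-mediated intramolecular nucleophilic acyl substitution, none of which has been used to contract a macrolactone to a medium carbocycle.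

**Step 13**
Reactants: 23 (1(10)E,4E,6R)-13-acetoxy-8-oxogermacra-1(10),4,7(11)-trien-12,6-olide
Product: 24 (1(10)E,4E,6R,8S)-13-acetoxy-8-hydroxygermacra-1(10),4,7(11)-trien-12,6-olide (8α-OH)
Conditions: (R)-2-methyl-CBS-oxazaborolidine (0.5 equiv), catecholborane (1.5 equiv), toluene, −78 °C
Reagents that add atoms: none
Why: Corey–Bakshi–Shibata reduction: the (R)-oxazaborolidine binds the enone with the large tetrasubstituted alkenyl group (C7) away from the catalyst and delivers hydride to give the 8S alcohol under reagent control, and catecholborane at −78 °C does not hydroborate the olefins or touch the lactone.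

**Step 14**
Reactants: 24 (1(10)E,4E,6R,8S)-13-acetoxy-8-hydroxygermacra-1(10),4,7(11)-trien-12,6-olide; 25 (R)-3-chloro-2-hydroxy-2-methylpropanoic acid
Product: 26 (1(10)E,4E,6R,8S)-13-acetoxy-8-[(2R)-3-chloro-2-hydroxy-2-methylpropanoyloxy]germacra-1(10),4,7(11)-trien-12,6-olide
Conditions: 25 (2 equiv), DIC (2 equiv), DMAP (0.2 equiv), CH2Cl2, 0 → 25 °C
Reagents that add atoms: none
Why: Steglich esterification acylates the secondary allylic alcohol with retention at C8 and C2′; the tertiary hydroxyl of 25 is too hindered to compete and the mild base does not close the chlorohydrin or translactonise.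

**Step 15**
Reactants: 26 (1(10)E,4E,6R,8S)-13-acetoxy-8-[(2R)-3-chloro-2-hydroxy-2-methylpropanoyloxy]germacra-1(10),4,7(11)-trien-12,6-olide
Product: 27 (1R,4R,5R,6S,8S,10R)-13-acetoxy-8-[(2R)-3-chloro-2-hydroxy-2-methylpropanoyloxy]-1,10:4,5-diepoxygermacr-7(11)-en-12,6-olide (CNP0255009.1)
Conditions: mCPBA (2.3 equiv), NaHCO3, CH2Cl2, 0 °C
Reagents that add atoms: meta-chloroperoxybenzoic acid OOC(=O)c1cccc(Cl)c1
Why: Prilezhaev epoxidation: both electron-rich E-trisubstituted olefins react stereospecifically (the butenolide olefin is electron-poor and inert) from the exposed outer faces of the crown conformer of the E,E-cyclodeca-1,5-diene, as in the costunolide/parthenolide series, giving the trans 1β,10α- and 4α,5β-epoxides (1R,10R,4R,5R).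

**Compound list**
1 | tert-butyl(but-3-yn-1-yloxy)dimethylsilane | C#CCCO[Si](C)(C)C(C)(C)C | starting material
2 | dimethyl[(E)-4-(tert-butyldimethylsilyloxy)-2-methylbut-1-en-1-yl]alane | C[Al](C)/C=C(\C)CCO[Si](C)(C)C(C)(C)C | intermediate
3 | (E)-tert-butyl[(4-iodo-3-methylbut-3-en-1-yl)oxy]dimethylsilane | I/C=C(\C)CCO[Si](C)(C)C(C)(C)C | intermediate
4 | (4-bromobut-1-yn-1-yl)trimethylsilane | C[Si](C)(C)C#CCCBr | starting material
5 | [4-(trimethylsilyl)but-3-yn-1-yl]zinc bromide | C[Si](C)(C)C#CCC[Zn]Br | intermediate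
6 | (E)-tert-butyldimethyl{[3-methyl-8-(trimethylsilyl)oct-3-en-7-yn-1-yl]oxy}silane | C[Si](C)(C)C#CCC/C=C(\C)CCO[Si](C)(C)C(C)(C)C | intermediate
7 | (E)-tert-butyldimethyl[(3-methyloct-3-en-7-yn-1-yl)oxy]silane | C#CCC/C=C(\C)CCO[Si](C)(C)C(C)(C)C | intermediate
8 | dimethyl[(1E,5E)-8-(tert-butyldimethylsilyloxy)-2,6-dimethylocta-1,5-dien-1-yl]alane | C[Al](C)/C=C(\C)CC/C=C(\C)CCO[Si](C)(C)C(C)(C)C | intermediate
9 | lithium butyldimethyl[(1E,5E)-8-(tert-butyldimethylsilyloxy)-2,6-dimethylocta-1,5-dien-1-yl]alanate | [Li+].CCCC[Al-](C)(C)/C=C(\C)CC/C=C(\C)CCO[Si](C)(C)C(C)(C)C | intermediate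
10 | (2E,6E)-9-(tert-butyldimethylsilyloxy)-3,7-dimethylnona-2,6-dien-1-ol | OC/C=C(\C)CC/C=C(\C)CCO[Si](C)(C)C(C)(C)C | intermediate
11 | (2E,6E)-9-(tert-butyldimethylsilyloxy)-3,7-dimethylnona-2,6-dienal | O=C/C=C(\C)CC/C=C(\C)CCO[Si](C)(C)C(C)(C)C | intermediate
12 | tert-butyldiphenyl(prop-2-yn-1-yloxy)silane | C#CCO[Si](c1ccccc1)(c2ccccc2)C(C)(C)C | starting material
13 | methyl[3-(tert-butyldiphenylsilyloxy)prop-1-yn-1-yl]zinc | C[Zn]C#CCO[Si](c1ccccc1)(c2ccccc2)C(C)(C)C | intermediate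
14 | methylzinc (4S,5E,9E)-12-(tert-butyldimethylsilyloxy)-1-(tert-butyldiphenylsilyloxy)-6,10-dimethyldodeca-5,9-dien-2-yn-4-olate | C[Zn]O[C@H](C#CCO[Si](c1ccccc1)(c2ccccc2)C(C)(C)C)/C=C(\C)CC/C=C(\C)CCO[Si](C)(C)C(C)(C)C | intermediate
15 | (4S,5E,9E)-12-(tert-butyldimethylsilyloxy)-1-(tert-butyldiphenylsilyloxy)-6,10-dimethyldodeca-5,9-dien-2-yn-4-yl methyl carbonate | COC(=O)O[C@H](C#CCO[Si](c1ccccc1)(c2ccccc2)C(C)(C)C)/C=C(\C)CC/C=C(\C)CCO[Si](C)(C)C(C)(C)C | intermediate
16 | methyl (Ra,5E,9E)-12-(tert-butyldimethylsilyloxy)-2-[(tert-butyldiphenylsilyloxy)methyl]-6,10-dimethyldodeca-2,3,5,9-tetraenoate | COC(=O)C(CO[Si](c1ccccc1)(c2ccccc2)C(C)(C)C)=[C@]=C([H])/C=C(\C)CC/C=C(\C)CCO[Si](C)(C)C(C)(C)C | intermediate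
17 | (5R)-5-[(1E,5E)-8-(tert-butyldimethylsilyloxy)-2,6-dimethylocta-1,5-dien-1-yl]-3-[(tert-butyldiphenylsilyloxy)methyl]-4-iodofuran-2(5H)-one | O=C1O[C@H](/C=C(\C)CC/C=C(\C)CCO[Si](C)(C)C(C)(C)C)C(I)=C1CO[Si](c2ccccc2)(c3ccccc3)C(C)(C)C | intermediate
18 | (3E,7E)-8-{(2R)-4-[(tert-butyldiphenylsilyloxy)methyl]-3-iodo-5-oxo-2,5-dihydrofuran-2-yl}-3,7-dimethylocta-3,7-dienoic acid | OC(=O)C/C(C)=C/CC/C(C)=C/[C@H]1OC(=O)C(CO[Si](c2ccccc2)(c3ccccc3)C(C)(C)C)=C1I | intermediate
19 | (3E,7E)-8-[(2R)-4-(hydroxymethyl)-3-iodo-5-oxo-2,5-dihydrofuran-2-yl]-3,7-dimethylocta-3,7-dienoic acid | OC(=O)C/C(C)=C/CC/C(C)=C/[C@H]1OC(=O)C(CO)=C1I | intermediate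
20 | 13-membered macrolactone of 19 (C8 carboxyl to C13–O; 6R, 1(10)E, 4E; 7-iodo; 12,6-butenolide bridging C11 and C6) | O=C1C/C(C)=C/CC/C(C)=C/[C@H]2OC(=O)C(CO1)=C2I | intermediate
21 | C7-chloromagnesio analogue of 20 (I replaced by MgCl) | O=C1C/C(C)=C/CC/C(C)=C/[C@H]2OC(=O)C(CO1)=C2[Mg]Cl | intermediate
22 | chloromagnesium 13-alkoxide of (1(10)E,4E,6R)-13-hydroxy-8-oxogermacra-1(10),4,7(11)-trien-12,6-olide | Cl[Mg]OCC1=C2C(=O)C/C(C)=C/CC/C(C)=C/[C@H]2OC1=O | intermediate
23 | (1(10)E,4E,6R)-13-acetoxy-8-oxogermacra-1(10),4,7(11)-trien-12,6-olide | CC(=O)OCC1=C2C(=O)C/C(C)=C/CC/C(C)=C/[C@H]2OC1=O | intermediate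
24 | (1(10)E,4E,6R,8S)-13-acetoxy-8-hydroxygermacra-1(10),4,7(11)-trien-12,6-olide | CC(=O)OCC1=C2[C@@H](O)C/C(C)=C/CC/C(C)=C/[C@H]2OC1=O | intermediate
25 | (R)-3-chloro-2-hydroxy-2-methylpropanoic acid | OC(=O)[C@@](C)(O)CCl | starting material
26 | (1(10)E,4E,6R,8S)-13-acetoxy-8-[(2R)-3-chloro-2-hydroxy-2-methylpropanoyloxy]germacra-1(10),4,7(11)-trien-12,6-olide | CC(=O)OCC1=C2[C@@H](OC(=O)[C@@](C)(O)CCl)C/C(C)=C/CC/C(C)=C/[C@H]2OC1=O | intermediate
27 | (1R,4R,5R,6S,8S,10R)-13-acetoxy-8-[(2R)-3-chloro-2-hydroxy-2-methylpropanoyloxy]-1,10:4,5-diepoxygermacr-7(11)-en-12,6-olide | CC(=O)OCC1=C2[C@@H](OC(=O)[C@@](C)(O)CCl)C[C@@]3(C)O[C@@H]3CC[C@@]3(C)O[C@@H]3[C@H]2OC1=O | target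

The C6 descriptor changes from R (17–26) to S (27) only because the CIP ranking of C5 rises on epoxidation; the spatial arrangement (6α-O) is unchanged.

**Totals**
Total step count: 15. Longest linear sequence: 15 (from 1; compounds 4, 12 and 25 are used as purchased).

**Three steps most likely to fail**

Step 7 (Pd carbonylation). The carbonate in 15 is allylic as well as propargylic, so π-allyl formation, erosion of the centre-to-axis transfer, or thermal [1,5]-H shift of the vinylallene 16 could intervene. The fallback sets out from 11 and comes back at 17, using a sigmatropic route with no ionisation. Compound 11 is alkynylated with 12 using ZnMe2 and the antipodal (S,S)-ProPhenol and quenched with water to give (4R,5E,9E)-12-(tert-butyldimethylsilyloxy)-1-(tert-butyldiphenylsilyloxy)-6,10-dimethyldodeca-5,9-dien-2-yn-4-ol F1. O-Alkylation (KH, Bu3SnCH2I, THF) gives its tributylstannylmethyl ether F2. Tin–lithium exchange (n-BuLi, THF, −78 °C) triggers a [2,3]-Wittig–Still rearrangement across the alkyne; it is suprafacial, so the new CH2OH is syn to the departing oxygen, and gives the (Sa)-2,3-allenol (Sa,5E,9E)-12-(tert-butyldimethylsilyloxy)-2-[(tert-butyldiphenylsilyloxy)methyl]-6,10-dimethyldodeca-2,3,5,9-tetraen-1-ol F3. Dess–Martin oxidation gives the (Ra)-allenal F4 and Pinnick oxidation (NaClO2, NaH2PO4, 2-methyl-2-butene) the (Ra)-allenoic acid F5. Iodolactonisation of F5 (I2, NaHCO3, MeCN–H2O) gives 17, with net retention at C6 relative to F1.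

Step 12 (the new ring contraction). The alkenylmagnesium could be protonated, enolise the C9 position, or give a hemiketal/furan after acyl transfer. The fallback sets out from 17 and comes back at 23, using a known Nozaki–Hiyama–Kishi macrocyclisation. Selective removal of the primary TBS ether (HF·pyridine, pyridine–THF, 0 °C) gives (5R)-5-[(1E,5E)-8-hydroxy-2,6-dimethylocta-1,5-dien-1-yl]-3-[(tert-butyldiphenylsilyloxy)methyl]-4-iodofuran-2(5H)-one F6. Dess–Martin oxidation (NaHCO3) gives the β,γ-unsaturated aldehyde (3E,7E)-8-{(2R)-4-[(tert-butyldiphenylsilyloxy)methyl]-3-iodo-5-oxo-2,5-dihydrofuran-2-yl}-3,7-dimethylocta-3,7-dienal F7. Intramolecular coupling of the C7 iodide with the C8 aldehyde (CrCl2, NiCl2 cat., DMSO–THF, high dilution) closes the 10-membered ring to (6R)-13-(tert-butyldiphenylsilyloxy)-8-hydroxygermacra-1(10),4,7(11)-trien-12,6-olide (C8 epimers) F8. Dess–Martin oxidation gives the 8-ketone (6R)-13-(tert-butyldiphenylsilyloxy)-8-oxogermacra-1(10),4,7(11)-trien-12,6-olide F9. HF·pyridine gives (6R)-13-hydroxy-8-oxogermacra-1(10),4,7(11)-trien-12,6-olide F10 (partly as its cyclic hemiketal), and Ac2O/pyridine gives 23.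

Step 15 (double epoxidation). The face selectivity rests on the crown conformation, which the 7(11)-ene lactone and the C8 ester could perturb. The fallback sets out from 24 and comes back at 27, using hydroxyl-directed oxygen delivery for the 1(10)-olefin. The homoallylic 8α-hydroxyl of 24 directs VO(acac)2/t-BuOOH (CH2Cl2, 0 °C) to the C1=C10 face that gives the required 1,3-syn relationship between O8 and the C10–O bond, forming (1R,4E,6R,8S,10R)-13-acetoxy-1,10-epoxy-8-hydroxygermacra-4,7(11)-dien-12,6-olide F11. Esterification with 25 (DIC, DMAP) gives the 8-O-[(2R)-3-chloro-2-hydroxy-2-methylpropanoyl] ester F12. mCPBA (1.1 equiv, NaHCO3, CH2Cl2, 0 °C) then epoxidises the single remaining C4=C5 olefin from its outer face to give 27.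

**Further compounds**
F1 | step 7 | (4R,5E,9E)-12-(tert-butyldimethylsilyloxy)-1-(tert-butyldiphenylsilyloxy)-6,10-dimethyldodeca-5,9-dien-2-yn-4-ol | O[C@@H](C#CCO[Si](c1ccccc1)(c2ccccc2)C(C)(C)C)/C=C(\C)CC/C=C(\C)CCO[Si](C)(C)C(C)(C)C
F2 | step 7 | tributylstannylmethyl ether of F1 (4R) | CCCC[Sn](CCCC)(CCCC)CO[C@@H](C#CCO[Si](c1ccccc1)(c2ccccc2)C(C)(C)C)/C=C(\C)CC/C=C(\C)CCO[Si](C)(C)C(C)(C)C
F3 | step 7 | (Sa,5E,9E)-12-(tert-butyldimethylsilyloxy)-2-[(tert-butyldiphenylsilyloxy)methyl]-6,10-dimethyldodeca-2,3,5,9-tetraen-1-ol | OCC(CO[Si](c1ccccc1)(c2ccccc2)C(C)(C)C)=[C@]=C([H])/C=C(\C)CC/C=C(\C)CCO[Si](C)(C)C(C)(C)C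
F4 | step 7 | (Ra,5E,9E)-12-(tert-butyldimethylsilyloxy)-2-[(tert-butyldiphenylsilyloxy)methyl]-6,10-dimethyldodeca-2,3,5,9-tetraenal | O=CC(CO[Si](c1ccccc1)(c2ccccc2)C(C)(C)C)=[C@]=C([H])/C=C(\C)CC/C=C(\C)CCO[Si](C)(C)C(C)(C)C
F5 | step 7 | (Ra,5E,9E)-12-(tert-butyldimethylsilyloxy)-2-[(tert-butyldiphenylsilyloxy)methyl]-6,10-dimethyldodeca-2,3,5,9-tetraenoic acid | OC(=O)C(CO[Si](c1ccccc1)(c2ccccc2)C(C)(C)C)=[C@]=C([H])/C=C(\C)CC/C=C(\C)CCO[Si](C)(C)C(C)(C)C
F6 | step 12 | (5R)-5-[(1E,5E)-8-hydroxy-2,6-dimethylocta-1,5-dien-1-yl]-3-[(tert-butyldiphenylsilyloxy)methyl]-4-iodofuran-2(5H)-one | OCC/C(C)=C/CC/C(C)=C/[C@H]1OC(=O)C(CO[Si](c2ccccc2)(c3ccccc3)C(C)(C)C)=C1I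
F7 | step 12 | (3E,7E)-8-{(2R)-4-[(tert-butyldiphenylsilyloxy)methyl]-3-iodo-5-oxo-2,5-dihydrofuran-2-yl}-3,7-dimethylocta-3,7-dienal | O=CC/C(C)=C/CC/C(C)=C/[C@H]1OC(=O)C(CO[Si](c2ccccc2)(c3ccccc3)C(C)(C)C)=C1I
F8 | step 12 | (1(10)E,4E,6R)-13-(tert-butyldiphenylsilyloxy)-8-hydroxygermacra-1(10),4,7(11)-trien-12,6-olide (C8 epimers) | CC(C)(C)[Si](OCC1=C2C(O)C/C(C)=C/CC/C(C)=C/[C@H]2OC1=O)(c3ccccc3)c4ccccc4
F9 | step 12 | (1(10)E,4E,6R)-13-(tert-butyldiphenylsilyloxy)-8-oxogermacra-1(10),4,7(11)-trien-12,6-olide | CC(C)(C)[Si](OCC1=C2C(=O)C/C(C)=C/CC/C(C)=C/[C@H]2OC1=O)(c3ccccc3)c4ccccc4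
F10 | step 12 | (1(10)E,4E,6R)-13-hydroxy-8-oxogermacra-1(10),4,7(11)-trien-12,6-olide | OCC1=C2C(=O)C/C(C)=C/CC/C(C)=C/[C@H]2OC1=O
F11 | step 15 | (1R,4E,6R,8S,10R)-13-acetoxy-1,10-epoxy-8-hydroxygermacra-4,7(11)-dien-12,6-olide | CC(=O)OCC1=C2[C@@H](O)C[C@@]3(C)O[C@@H]3CC/C(C)=C/[C@H]2OC1=O
F12 | step 15 | (1R,4E,6R,8S,10R)-13-acetoxy-8-[(2R)-3-chloro-2-hydroxy-2-methylpropanoyloxy]-1,10-epoxygermacra-4,7(11)-dien-12,6-olide | CC(=O)OCC1=C2[C@@H](OC(=O)[C@@](C)(O)CCl)C[C@@]3(C)O[C@@H]3CC/C(C)=C/[C@H]2OC1=O
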